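The strategy cuts ring C (the carbocycle) at two bonds: from the N-bearing enamine carbon to the oxygenated quaternary carbon, and from the carbinol carbon to the ring-fusion CH. One thermal intramolecular Diels–Alder reaction of a 2-amidofuran with a tethered enol lactone makes both bonds and closes ring C and the pyrrolidine. The oxygen bridge then opens to give an enamide and a ketone. The step exploits the para relationship in ring C between the enamine carbon on nitrogen and the carbinol carbon, with the lactone-bearing quaternary carbon next to the former. This pattern maps onto furan C-2 and C-5. The precursor is a furo[2,3-b]azepin-7-one whose nitrogen bears a CH(methyl-lactone)CH2 arm ending in a 5-substituted furan-2(3H)-one.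

Key step: step 18

Assumption: nucleophiles attack the (S)-configured N-tert-butanesulfinyl aldimine on its Re face through the lithium-bridged closed transition state, which here coincides with the Felkin–Anh preference of the α-alkoxy imine.

Step 1
Reactants: 1 3,4-dibromofuran
Product: 3 3-bromo-4-ethylfuran, via 4-bromo-3-furyllithium 2 (not isolated)
Conditions: n-BuLi (1.0 equiv), Et2O, −78 °C; EtOTf, −78 to −20 °C
Reagents that add atoms: ethyl trifluoromethanesulfonate, CCOS(=O)(=O)C(F)(F)F
Why: Bromine–lithium exchange stops after one bromine, and the cold 3-furyllithium is alkylated by the hard triflate before it can isomerise to the 2-lithio species, which fixes the 3,4-pattern that a monobromofuran cannot supply.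

Step 2
Reactants: 3 3-bromo-4-ethylfuran; 4 (4-ethoxy-4-oxobutyl)zinc bromide
Product: 5 ethyl 4-(4-ethylfuran-3-yl)butanoate
Conditions: Pd(OAc)2 (2 mol%), SPhos (4 mol%), THF, 50 °C
Reagents that add atoms: none
Why: Negishi coupling of a heteroaryl bromide with a primary, ester-bearing alkylzinc halide, in which the biaryl phosphine lets reductive elimination outrun β-hydride loss.

Step 3
Reactants: 5 ethyl 4-(4-ethylfuran-3-yl)butanoate
Product: 6 ethyl 4-(2,5-dibromo-4-ethylfuran-3-yl)butanoate
Conditions: NBS (2.1 equiv), DMF, 0 °C, dark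
Reagents that add atoms: N-bromosuccinimide, O=C1CCC(=O)N1Br
Why: Electrophilic bromination of a furan goes to the α-positions, and since the two α-carbons of a 3,4-dialkylfuran cannot be told apart both are brominated and the regiochemistry is settled later by reach (step 15).

Step 4
Reactants: 6 ethyl 4-(2,5-dibromo-4-ethylfuran-3-yl)butanoate
Product: 7 4-(2,5-dibromo-4-ethylfuran-3-yl)butanoic acid
Conditions: LiOH, THF/H2O, 0 °C to rt; 1 M HCl to pH 3
Reagents that add atoms: lithium hydroxide, [Li+].[OH-]
Why: Ester saponification, which the dibromofuran tolerates because it has no free α-position.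

Step 5
Reactants: 8 succinic anhydride
Product: 9 4-(benzyloxy)-4-oxobutanoic acid
Conditions: BnOH, DMAP (10 mol%), PhMe, 80 °C
Reagents that add atoms: benzyl alcohol, OCc1ccccc1
Why: Nucleophile-catalysed alcoholysis of a cyclic anhydride stops at the half ester.

Step 6
Reactants: 9 4-(benzyloxy)-4-oxobutanoic acid; 10 mono-tert-butyl malonate
Product: 12 6-benzyl 1-tert-butyl 3-oxohexanedioate, via acyl imidazolide 11 (not isolated)
Conditions: CDI, THF, rt; then 10, MgCl2, Et3N, MeCN, rt; 1 M HCl work-up
Reagents that add atoms: none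
Why: Masamune–Brooks acylation, in which the magnesium enolate of the malonate half ester attacks the acyl imidazolide and loses CO2, giving a β-keto ester with two differently cleavable esters.

Step 7
Reactants: 12 6-benzyl 1-tert-butyl 3-oxohexanedioate
Product: 13 6-(benzyloxy)-3,6-dioxohexanoic acid
Conditions: TFA, CH2Cl2, 0 °C; used at once
Reagents that add atoms: none
Why: Acidolysis of the tert-butyl ester (loss of isobutene) spares the benzyl ester, and the β-keto acid survives if kept cold.

Step 8
Reactants: 14 (S)-5-(hydroxymethyl)dihydrofuran-2(3H)-one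
Product: 15 (S)-5-[(benzyloxy)methyl]dihydrofuran-2(3H)-one
Conditions: BnOC(=NH)CCl3, TfOH (5 mol%), CH2Cl2/cyclohexane, 0 °C to rt
Reagents that add atoms: benzyl 2,2,2-trichloroacetimidate, N=C(OCc1ccccc1)C(Cl)(Cl)Cl
Why: Acid-catalysed O-benzylation with the trichloroacetimidate avoids the alkoxide that would translactonise or racemise the hydroxymethyl lactone.

Step 9
Reactants: 15 (S)-5-[(benzyloxy)methyl]dihydrofuran-2(3H)-one
Product: 19 (S)-5-[(benzyloxy)methyl]-3-methylenedihydrofuran-2(3H)-one, via lithium enolate 16 (not isolated), via Mannich base 17 (not isolated), via methiodide 18 (not isolated)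
Conditions: LDA, THF, −78 °C; CH2=NMe2 I, −78 °C to rt; MeI, THF, rt; aq NaHCO3, CH2Cl2
Reagents that add atoms: Eschenmoser's salt, C[N+](C)=C.[I-]
Why: α-Methylenation by the Mannich, quaternisation and Hofmann elimination sequence on the lactone enolate, which leaves the C-5 centre untouched.

Step 10
Reactants: 19 (S)-5-[(benzyloxy)methyl]-3-methylenedihydrofuran-2(3H)-one
Product: 20 (3S,5S)-5-(hydroxymethyl)-3-methyldihydrofuran-2(3H)-one
Conditions: H2 (1 atm), 10% Pd/C, EtOH, rt
Reagents that add atoms: none
Why: Heterogeneous hydrogenation delivers H2 to the alkene face anti to the C-5 side chain, which sets the (3S) methyl cis to it, and the same catalyst then hydrogenolyses the benzyl ether.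

Step 11
Reactants: 20 (3S,5S)-5-(hydroxymethyl)-3-methyldihydrofuran-2(3H)-one
Product: 22 (S,E)-2-methyl-N-{[(2S,4S)-4-methyl-5-oxotetrahydrofuran-2-yl]methylidene}propane-2-sulfinamide, via aldehyde 21 (not isolated)
Conditions: TEMPO (10 mol%), PhI(OAc)2, CH2Cl2, rt; aqueous wash, dry; (S)-t-BuS(O)NH2, CuSO4, CH2Cl2, rt
Reagents that add atoms: (S)-2-methylpropane-2-sulfinamide, CC(C)(C)[S@](=O)N
Why: Oxoammonium (TEMPO) oxidation stops at the aldehyde, which is condensed without isolation under neutral dehydration so that the labile α-alkoxy centre keeps its configuration (sulfinyl imine formation).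

Step 12
Reactants: 22 sulfinyl imine; 13 6-(benzyloxy)-3,6-dioxohexanoic acid
Product: 23 benzyl (6R)-6-{[(S)-tert-butylsulfinyl]amino}-6-[(2S,4S)-4-methyl-5-oxotetrahydrofuran-2-yl]-4-oxohexanoate
Conditions: 13 (1.5 equiv), LiOEt (0.5 equiv), THF, 0 °C to rt
Reagents that add atoms: none
Why: Decarboxylative Mannich reaction of a β-keto acid with an N-tert-butanesulfinyl aldimine, in which bond formation is regiospecific at the carboxyl-bearing CH2 and the lithium-bridged closed transition state sends it to the Re face of the (S)-sulfinyl imine, matched with the Felkin–Anh bias, giving the (R) amine carbon.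

Step 13
Reactants: 23 sulfinamide keto ester; 7 4-(2,5-dibromo-4-ethylfuran-3-yl)butanoic acid
Product: 26 benzyl (6R)-6-[4-(2,5-dibromo-4-ethylfuran-3-yl)butanamido]-6-[(2S,4S)-4-methyl-5-oxotetrahydrofuran-2-yl]-4-oxohexanoate, via amine hydrochloride 24 (not isolated), via mixed anhydride 25 (not isolated)
Conditions: 23, 4 M HCl in dioxane, Et2O, 0 °C, evaporate; 7, i-BuOCOCl, NMM, THF, −20 °C; then 24, NMM, −20 to 0 °C
Reagents that add atoms: none
Why: Acidic N–S cleavage followed by mixed-anhydride acylation, with the amine set free only in the presence of the cold preformed anhydride so that N-acylation outruns attack of the amine on its own γ-lactone (lactone-to-lactam shift).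

Step 14
Reactants: 26 keto amide
Product: 27 benzyl 3-{2-[(2R)-2-[4-(2,5-dibromo-4-ethylfuran-3-yl)butanamido]-2-[(2S,4S)-4-methyl-5-oxotetrahydrofuran-2-yl]ethyl]-1,3-dioxolan-2-yl}propanoate
Conditions: (Me3SiOCH2)2, Me3SiOTf (10 mol%), CH2Cl2, −78 to −20 °C
Reagents that add atoms: 1,2-bis(trimethylsilyloxy)ethane, C[Si](C)(C)OCCO[Si](C)(C)C
Why: Noyori ketalisation under aprotic silyl triflate catalysis masks the ketone, which removes the acidic CH2 next to the N-bearing carbon and so shuts off retro-Michael loss of the amide in the basic coupling that follows.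

Step 15
Reactants: 27 ketal amide
Product: 28 benzyl 3-{2-[(2R)-2-(2-bromo-3-ethyl-7-oxo-4,5,6,7-tetrahydro-8H-furo[2,3-b]azepin-8-yl)-2-[(2S,4S)-4-methyl-5-oxotetrahydrofuran-2-yl]ethyl]-1,3-dioxolan-2-yl}propanoate
Conditions: CuI (20 mol%), trans-N,N'-dimethylcyclohexane-1,2-diamine (40 mol%), K3PO4, PhMe (0.01 M), 100 °C
Reagents that add atoms: none
Why: Intramolecular Goldberg amidation (copper-catalysed amidation of 2-bromofurans is established), in which the copper amidate can reach only the bromide next to the acyl chain and closes the seven-membered lactam, while high dilution suppresses intermolecular reaction at the remote bromide.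

Step 16
Reactants: 28 bromo amidofuran ketal ester
Product: 29 3-{2-[(2R)-2-(3-ethyl-7-oxo-4,5,6,7-tetrahydro-8H-furo[2,3-b]azepin-8-yl)-2-[(2S,4S)-4-methyl-5-oxotetrahydrofuran-2-yl]ethyl]-1,3-dioxolan-2-yl}propanoic acid
Conditions: H2 (1 atm), 10% Pd/C, Et3N (1.1 equiv), EtOAc, rt; pH 4 buffer
Reagents that add atoms: none
Why: Catalytic hydrogenolysis removes the spare C–Br bond and the benzyl ester in one buffered operation, faster than any saturation of the trisubstituted furan.

Step 17
Reactants: 29 ketal acid
Product: 31 3-ethyl-8-{(1R)-1-[(2S,4S)-4-methyl-5-oxotetrahydrofuran-2-yl]-2-(5-oxo-4,5-dihydrofuran-2-yl)ethyl}-4,5,6,8-tetrahydro-7H-furo[2,3-b]azepin-7-one, via keto acid 30 (not isolated)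
Conditions: AcOH/THF/H2O, 40 °C, evaporate with PhMe; Ac2O, NaOAc (20 mol%), PhMe, 80 °C
Reagents that add atoms: water, O
Why: Mild ketal hydrolysis followed by enol-lactonisation of the γ-keto acid through its mixed anhydride, where the endocyclic furan-2(3H)-one is favoured because the chain CH2 is less hindered than the CH2 beside the branched N-bearing carbon and the endocyclic isomer is the more stable enol ester.

Step 18
Reactants: 31 amidofuran enol lactone
Product: 34 tetracyclic enamide ketone lactam (cis-fused lactone without methyl; ethyl trans to the lactone oxygen; pendant lactone cis to the ring-fusion CH), via oxanorbornene 32 (not isolated), via zwitterion 33 (not isolated)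
Conditions: PhMe (0.01 M), BHT (5 mol%), silylated sealed tube, 155 °C
Reagents that add atoms: none
Why: Proposed new method: heating lets furan C-2 and C-5 of the electron-rich amidofuran add suprafacially across the strained endocyclic enol-ester C=C to give oxanorbornene 32, whose N,O-ketal C–O bond is expelled by the nitrogen lone pair (zwitterion 33), and a 1,2-hydride shift from the alkoxide carbon to the neighbouring cationic carbon delivers enamide ketone 34. The closest known reactions are the thermal intramolecular Diels–Alder reactions of 2-amidofurans with unactivated tethered alkenes, cyclic trisubstituted ones included, that end in hexahydroindolinones, and the thermal addition of the cyclic enol ester vinylene carbonate to furan; an enol lactone has not served as the tethered partner. The pyrrolidine closes over the three-atom N–CH–CH2 tether, which lies exo (syn to the oxygen bridge), and ring C is the six-membered ring of the [4+2] event itself. The quaternary carbon and the ring-fusion CH come out cis because the alkene is locked Z in its ring, their sense relative to the N–CH centre follows from A(1,3) strain (that C–H eclipses the lactam C=O and the methyl-lactone points away, so the alkene reaches only the furan face that places the pendant lactone cis to the ring-fusion CH), and the ethyl-bearing carbon is set by the hydride moving across the face opposite the departed bridge oxygen, which is also the less strained pseudoaxial position. The step needs cycloaddition to outrun migration of the enol-lactone double bond into conjugation, and the β-acyloxy ketone must not enolise and lose its carboxylate, which would aromatise ring C. The short tether, the ring strain of the dienophile and a neutral, dilute, acid- and base-free medium serve both needs, and 34 is reduced at once.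

Step 19
Reactants: 34 enamide ketone lactam
Product: 35 enamide carbinol lactam (hydroxyl cis to the fused lactone, trans to ethyl)
Conditions: LiBH(s-Bu)3, THF, −78 °C; AcOH quench at −78 °C
Reagents that add atoms: none
Why: Bulky-hydride reduction of a hindered cyclohexanone, in which the reagent takes the equatorial trajectory on the face opposite the fused lactone because the axial path is closed by the pseudoaxial lactone oxygen 1,3 to the carbonyl, so the axial (R) carbinol cis to the lactone should result, while the low temperature and acidic quench keep the β-acyloxy ketone from enolising.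

Step 20
Reactants: 35 enamide carbinol lactam
Product: 36 triethylsilyl ether of 35
Conditions: Et3SiOTf, 2,6-lutidine, CH2Cl2, −40 °C
Reagents that add atoms: triethylsilyl trifluoromethanesulfonate, CC[Si](CC)(CC)OS(=O)(=O)C(F)(F)F
Why: Silylation of the hindered axial alcohol with the silyl triflate and a non-nucleophilic base shields it from the strong base and the thionating agent to come and prevents acyl migration between the two cis oxygens.

Step 21
Reactants: 36 silyl ether
Product: 40 α-methylene derivative of the fused lactone of 36, via lithium enolate 37 (not isolated), via Mannich base 38 (not isolated), via methiodide 39 (not isolated)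
Conditions: LDA (1.1 equiv), THF, −78 °C; CH2=NMe2 I, −78 °C to rt; MeI, THF, rt; aq NaHCO3, CH2Cl2
Reagents that add atoms: Eschenmoser's salt, C[N+](C)=C.[I-]
Why: The same Mannich, quaternisation and elimination methylenation, in which one equivalent of LDA takes the fused-lactone CH2, more acidic than the lactam CH2 and kinetically far more accessible than the tertiary α-C–H of the pendant lactone.

Step 22
Reactants: 40 α-methylene lactone
Product: 41 silyl ether lactam with the (R) methyl on the concave face of the fused lactone
Conditions: H2 (1 atm), 10% Pd/C, EtOAc, rt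
Reagents that add atoms: none
Why: Heterogeneous hydrogenation adds H2 to the convex face of the cis-fused lactone (the face of the ring-fusion hydrogen), away from ring C and its silyloxy group, so the new methyl ends on the concave side, and the tetrasubstituted enamide is inert.

Step 23
Reactants: 41 methyl lactone lactam
Product: 42 thiolactam of 41
Conditions: Lawesson's reagent (0.6 equiv), PhMe, 80 °C
Reagents that add atoms: Lawesson's reagent, COc1ccc(cc1)P1(=S)SP(=S)(S1)c1ccc(OC)cc1
Why: Thionation with Lawesson's reagent discriminates by carbonyl nucleophilicity, amide before ester, so only the lactam becomes C=S.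

Step 24
Reactants: 42 thiolactam silyl ether
Product: 43 thiolactam carbinol
Conditions: HF·pyridine, pyridine, THF, 0 °C
Reagents that add atoms: none
Why: Fluoride-induced Si–O cleavage in a pyridine buffer frees the carbinol without forming the alkoxide that could move the lactone to the neighbouring oxygen.

Step 25
Reactants: 43 thiolactam carbinol
Product: 44 target CNP0154902.3
Conditions: Raney Ni (W-2, washed neutral), THF/EtOH, rt
Reagents that add atoms: none
Why: Raney nickel desulfurisation turns the thiolactam C=S into CH2 under neutral conditions that leave both lactones, the free alcohol and the tetrasubstituted enamine double bond alone.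

Compound list
1 | 3,4-dibromofuran | Brc1cocc1Br | starting material
2 | 4-bromo-3-furyllithium | [Li]c1cocc1Br | intermediate
3 | 3-bromo-4-ethylfuran | CCc1cocc1Br | intermediate
4 | (4-ethoxy-4-oxobutyl)zinc bromide | CCOC(=O)CCC[Zn]Br | starting material
5 | ethyl 4-(4-ethylfuran-3-yl)butanoate | CCOC(=O)CCCc1cocc1CC | intermediate
6 | ethyl 4-(2,5-dibromo-4-ethylfuran-3-yl)butanoate | CCOC(=O)CCCc1c(Br)oc(Br)c1CC | intermediate
7 | 4-(2,5-dibromo-4-ethylfuran-3-yl)butanoic acid | OC(=O)CCCc1c(Br)oc(Br)c1CC | intermediate
8 | succinic anhydride | O=C1CCC(=O)O1 | starting material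
9 | 4-(benzyloxy)-4-oxobutanoic acid | OC(=O)CCC(=O)OCc1ccccc1 | intermediate
10 | mono-tert-butyl malonate | CC(C)(C)OC(=O)CC(=O)O | starting material
11 | benzyl 4-(imidazol-1-yl)-4-oxobutanoate | O=C(CCC(=O)OCc1ccccc1)n1ccnc1 | intermediate
12 | 6-benzyl 1-tert-butyl 3-oxohexanedioate | CC(C)(C)OC(=O)CC(=O)CCC(=O)OCc1ccccc1 | intermediate
13 | 6-(benzyloxy)-3,6-dioxohexanoic acid | OC(=O)CC(=O)CCC(=O)OCc1ccccc1 | intermediate
14 | (S)-5-(hydroxymethyl)dihydrofuran-2(3H)-one | OC[C@@H]1CCC(=O)O1 | starting material
15 | (S)-5-[(benzyloxy)methyl]dihydrofuran-2(3H)-one | O=C1CC[C@@H](COCc2ccccc2)O1 | intermediate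
16 | lithium enolate of 15 | [Li+].[O-]C1=CC[C@@H](COCc2ccccc2)O1 | intermediate
17 | (5S)-5-[(benzyloxy)methyl]-3-[(dimethylamino)methyl]dihydrofuran-2(3H)-one | CN(C)CC1C[C@@H](COCc2ccccc2)OC1=O | intermediate
18 | methiodide of 17 | C[N+](C)(C)CC1C[C@@H](COCc2ccccc2)OC1=O.[I-] | intermediate
19 | (S)-5-[(benzyloxy)methyl]-3-methylenedihydrofuran-2(3H)-one | C=C1C[C@@H](COCc2ccccc2)OC1=O | intermediate
20 | (3S,5S)-5-(hydroxymethyl)-3-methyldihydrofuran-2(3H)-one | OC[C@@H]1C[C@H](C)C(=O)O1 | intermediate
21 | (2S,4S)-4-methyl-5-oxotetrahydrofuran-2-carbaldehyde | O=C[C@@H]1C[C@H](C)C(=O)O1 | intermediate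
22 | (S,E)-N-sulfinyl imine of 21 | CC(C)(C)[S@](=O)/N=C/[C@@H]1C[C@H](C)C(=O)O1 | intermediate
23 | benzyl (6R)-6-{[(S)-tert-butylsulfinyl]amino}-6-[(2S,4S)-4-methyl-5-oxotetrahydrofuran-2-yl]-4-oxohexanoate | CC(C)(C)[S@](=O)N[C@@H]([C@@H]1C[C@H](C)C(=O)O1)CC(=O)CCC(=O)OCc1ccccc1 | intermediate
24 | hydrochloride of the (6R)-amine from 23 | [Cl-].[NH3+][C@@H]([C@@H]1C[C@H](C)C(=O)O1)CC(=O)CCC(=O)OCc1ccccc1 | intermediate
25 | isobutyl carbonic anhydride of 7 | CCc1c(Br)oc(Br)c1CCCC(=O)OC(=O)OCC(C)C | intermediate
26 | keto amide (dibromofuryl butanamide of the amine) | CCc1c(Br)oc(Br)c1CCCC(=O)N[C@@H]([C@@H]1C[C@H](C)C(=O)O1)CC(=O)CCC(=O)OCc1ccccc1 | intermediate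
27 | ethylene ketal of 26 | CCc1c(Br)oc(Br)c1CCCC(=O)N[C@@H]([C@@H]1C[C@H](C)C(=O)O1)CC1(CCC(=O)OCc2ccccc2)OCCO1 | intermediate
28 | 2-bromo furo[2,3-b]azepin-7-one ketal benzyl ester | CCc1c(Br)oc2c1CCCC(=O)N2[C@@H]([C@@H]1C[C@H](C)C(=O)O1)CC1(CCC(=O)OCc3ccccc3)OCCO1 | intermediate
29 | furo[2,3-b]azepin-7-one ketal acid | CCc1coc2c1CCCC(=O)N2[C@@H]([C@@H]1C[C@H](C)C(=O)O1)CC1(CCC(=O)O)OCCO1 | intermediate
30 | furo[2,3-b]azepin-7-one γ-keto acid | CCc1coc2c1CCCC(=O)N2[C@@H]([C@@H]1C[C@H](C)C(=O)O1)CC(=O)CCC(=O)O | intermediate
31 | amidofuran enol lactone (precursor of the key step) | CCc1coc2c1CCCC(=O)N2[C@@H]([C@@H]1C[C@H](C)C(=O)O1)CC1=CCC(=O)O1 | intermediate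
32 | oxanorbornene cycloadduct (tether exo, lactone endo) | CCC1=C2CCCC(=O)N3[C@@H]([C@@H]4C[C@H](C)C(=O)O4)C[C@]4(OC(=O)C[C@@H]4[C@H]1O5)[C@]235 | intermediate
33 | ring-opened N-acyliminium alkoxide zwitterion | CCC1=C2CCCC(=O)[N+]3=C2[C@]2(C[C@@H]3[C@@H]3C[C@H](C)C(=O)O3)OC(=O)C[C@@H]2[C@H]1[O-] | intermediate
34 | tetracyclic enamide ketone lactam (product of the key step) | CC[C@H]1C2=C3N(C(=O)CCC2)[C@@H]([C@@H]2C[C@H](C)C(=O)O2)C[C@]32OC(=O)C[C@@H]2C1=O | intermediate
35 | enamide carbinol lactam | CC[C@H]1C2=C3N(C(=O)CCC2)[C@@H]([C@@H]2C[C@H](C)C(=O)O2)C[C@]32OC(=O)C[C@@H]2[C@@H]1O | intermediate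
36 | triethylsilyl ether of 35 | CC[C@H]1C2=C3N(C(=O)CCC2)[C@@H]([C@@H]2C[C@H](C)C(=O)O2)C[C@]32OC(=O)C[C@@H]2[C@@H]1O[Si](CC)(CC)CC | intermediate
37 | lithium enolate of the fused lactone of 36 | CC[C@H]1C2=C3N(C(=O)CCC2)[C@@H]([C@@H]2C[C@H](C)C(=O)O2)C[C@]32OC([O-])=C[C@@H]2[C@@H]1O[Si](CC)(CC)CC.[Li+] | intermediate
38 | α-(dimethylaminomethyl) fused lactone | CC[C@H]1C2=C3N(C(=O)CCC2)[C@@H]([C@@H]2C[C@H](C)C(=O)O2)C[C@]32OC(=O)C(CN(C)C)[C@@H]2[C@@H]1O[Si](CC)(CC)CC | intermediate
39 | methiodide of 38 | CC[C@H]1C2=C3N(C(=O)CCC2)[C@@H]([C@@H]2C[C@H](C)C(=O)O2)C[C@]32OC(=O)C(C[N+](C)(C)C)[C@@H]2[C@@H]1O[Si](CC)(CC)CC.[I-] | intermediate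
40 | α-methylene fused lactone | CC[C@H]1C2=C3N(C(=O)CCC2)[C@@H]([C@@H]2C[C@H](C)C(=O)O2)C[C@]32OC(=O)C(=C)[C@@H]2[C@@H]1O[Si](CC)(CC)CC | intermediate
41 | α-methyl fused lactone lactam silyl ether | CC[C@H]1C2=C3N(C(=O)CCC2)[C@@H]([C@@H]2C[C@H](C)C(=O)O2)C[C@]32OC(=O)[C@H](C)[C@@H]2[C@@H]1O[Si](CC)(CC)CC | intermediate
42 | thiolactam silyl ether | CC[C@H]1C2=C3N(C(=S)CCC2)[C@@H]([C@@H]2C[C@H](C)C(=O)O2)C[C@]32OC(=O)[C@H](C)[C@@H]2[C@@H]1O[Si](CC)(CC)CC | intermediate
43 | thiolactam carbinol | CC[C@H]1C2=C3N(C(=S)CCC2)[C@@H]([C@@H]2C[C@H](C)C(=O)O2)C[C@]32OC(=O)[C@H](C)[C@@H]2[C@@H]1O | intermediate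
44 | CNP0154902.3 | CC[C@H]1C2=C3N(CCCC2)[C@@H]([C@@H]2C[C@H](C)C(=O)O2)C[C@]32OC(=O)[C@H](C)[C@@H]2[C@@H]1O | target

Total step count: 25. Longest linear sequence: 18 steps (14 to 44, steps 8 to 25).

Steps most likely to fail

Step 18. What may go wrong:
- The cycloaddition may be too slow relative to migration of the enol-lactone double bond into conjugation.
- The β-acyloxy ketone may enolise, lose its carboxylate and aromatise ring C.

Step 19. What may go wrong:
- Facial selectivity may be poor, because the pseudoaxial ethyl group hinders the very face that the hydride must use.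
- The basic hydride may enolise the ketone.

The fallback replaces substrate control by catalyst control. It is a Corey–Bakshi–Shibata reduction of 34 with Me-CBS oxazaborolidine of the required handedness and catecholborane in toluene at −78 °C, which is non-basic. The catalyst should bind the carbonyl lone pair on the ethyl side, where only a hydrogen lies in the carbonyl plane. It should therefore treat the ring-fusion side as the large group and, with that handedness, deliver the (R) carbinol. The fallback runs from 34 to 35.

Step 17. What may go wrong: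
- Enolisation toward the CH2 beside the N-bearing carbon may give the exocyclic alkylidene lactone or expel the lactam nitrogen.
- Acid may erode the amidofuran.

The fallback replaces dehydrative acylation by elimination from a halolactone. It sets out from 30. Treatment with 1-chloro-N,N,2-trimethylpropenylamine in CH2Cl2 at 0 °C gives the acid chloride, which rests as its ring tautomer, 5-chloro lactone F1. 2,6-Lutidine at 0 °C then removes HCl through the unhindered ring CH2, and the sequence rejoins the route at 31.

Further compounds
F0 | step 19 | none | none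
F1 | step 17 | 5-chloro lactone (ring tautomer of the acid chloride of 30) | CCc1coc2c1CCCC(=O)N2[C@@H]([C@@H]1C[C@H](C)C(=O)O1)CC1(Cl)CCC(=O)O1
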